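**Retrosynthetic overview**

1. The C2 butanoate and C14 acetate go on last (C2 carbinol by reagent-controlled reduction of a ketone); the butenolide (O7–C19, C8=C17) comes from an intramolecular Horner–Wadsworth–Emmons reaction on a C8 ketone; the ten-membered ring is closed at C5=C6 by ring-closing metathesis.
2. The 11,12-epoxide forms when O11, released from a temporary γ-lactone (O11–C8(=O)–C9–C10), displaces a C12 mesylate with inversion.
3. Key disconnection: the cyclohexane (C1, C10–C14) is made in one flask by a [3+3] annulation forming C1–C14 and C11–C12, from a bis-silyl dinucleophile and a malonaldehyde mono-acetal (C12–C13–C14) of (2R,4R)-pentane-2,4-diol.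
4. Enabling feature: C11 carries oxygen and lies 1,4 to C8 through C10–C9, so O11–C8 can be tied as a furanone whose silyloxyfuran makes C11 a vinylogous nucleophile; C1 is α to C2 (acyl level); C12 and C14 are 1,3-dioxygenated across the C13 methylene.
5. Ring order: temporary furanone → cyclohexane (key step) → lactone opened, epoxide → ten-membered ring → butenolide.

Key step: step 6

Remark: carbons carry briarane numbers (C1 quaternary; C2 butanoyloxy carbon; C5=C6; C7 lactone CH–O; C8/C17/C19 butenolide β-carbon, α-carbon, carbonyl; C10 ring-fusion CH; C11/C12 epoxide; C14 acetoxy carbon; C15, C16, C18, C20 the methyls on C1, C5, C17, C11). β is the cyclohexane face carrying C15, α the opposite face; "aux" is the (2R,4R)-pentanediol-derived ether on O14; Ipc is isopinocampheyl.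

**Route**

Step 1
Reactants: 1 S-ethyl propanethioate
Product: 2 silyl ketene thioacetal of 1
Conditions: LiN(i-Pr)2, THF, −78 °C; Me3SiCl, −78 °C → rt
Reagents that add atoms: chlorotrimethylsilane C[Si](C)(C)Cl
Why: Kinetic enolisation of the thioester and O-silylation is the standard preparation of silyl ketene thioacetals; no stereocentre is formed.

Step 2
Reactants: 2 silyl ketene thioacetal; 3 5-methylfuran-2(5H)-one (racemic)
Product: 5 S-ethyl 2-(2-methyl-5-oxo-2,5-dihydrofuran-3-yl)propanethioate, via lactone silyl ketene acetal 4 (not isolated)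
Conditions: Me3SiOTf (5 mol%), CH2Cl2, −78 °C; then Pd(OAc)2 (1.05 equiv), MeCN, rt
Reagents that add atoms: none
Why: Mukaiyama–Michael addition of 2 to the butenolide β-carbon (C10) gives lactone silyl ketene acetal 4, which Saegusa–Ito oxidation with palladium diacetate should dehydrogenate to the C9=C10 butenolide; the stereocentres at C1 and C11 are erased in step 3.

Step 3
Reactants: 5 butenolide thioester
Product: 6 bis(trimethylsilyl) dinucleophile (2-silyloxyfuran carrying the C1 silyl ketene thioacetal)
Conditions: LiN(i-Pr)2 (2.3 equiv), Me3SiCl (2.6 equiv, present from the start), THF, −78 °C; used crude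
Reagents that add atoms: chlorotrimethylsilane C[Si](C)(C)Cl
Why: Amide-base enol silylation at C11 (γ-position of the butenolide, giving the aromatic 2-silyloxyfuran) and at C1 (α to the thioester) are both standard enolisations; the ketene thioacetal geometry is of no consequence because C2 becomes trigonal again.

Step 4
Reactants: 7 methyl 3,3-dimethoxypropanoate; 8 (2R,4R)-pentane-2,4-diol
Product: 9 methyl 2-[(4R,6R)-4,6-dimethyl-1,3-dioxan-2-yl]acetate
Conditions: pyridinium p-toluenesulfonate (5 mol%), toluene, 80 °C, 4 Å molecular sieves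
Reagents that add atoms: none
Why: Acid-catalysed transacetalisation driven by removal of methanol; the diol stereocentres are not touched.

Step 5
Reactants: 9 dioxane ester
Product: 10 2-[(4R,6R)-4,6-dimethyl-1,3-dioxan-2-yl]acetaldehyde
Conditions: i-Bu2AlH (1.05 equiv), CH2Cl2, −78 °C; aq. KNaC4H4O6
Reagents that add atoms: none
Why: Low-temperature partial reduction of an ester to the aldehyde by i-Bu2AlH.

Step 6
Reactants: 6 bis(trimethylsilyl) dinucleophile; 10 acetal aldehyde
Product: 13 annulated butenolide (cyclohexane C1/C10–C14 fused to the O11–C8 furanone; 12α-OH; 14α-O-aux), via aldehyde-tethered silyloxyfuran 11 (not isolated), via C12 trimethylsilyl ether 12 (not isolated)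
Conditions: t-BuMe2SiOTf (1.1 equiv), 2,6-di-tert-butyl-4-methylpyridine (0.2 equiv), CH2Cl2, −78 → −30 °C; aq. NaHCO3; citric acid, THF/H2O, 0 °C
Reagents that add atoms: tert-butyldimethylsilyl trifluoromethanesulfonate CC(C)(C)[Si](C)(C)OS(=O)(=O)C(F)(F)F
Why: Proposed new method: the silyl triflate should ionise the dioxane acetal of 10 (silyl triflates activate acetals in preference to aldehydes), the more nucleophilic ketene thioacetal carbon C1 of 6 attacks C14 with inversion at the acetal carbon (the established invertive opening of pentanediol acetals), which fixes C14 as R and silylates the released auxiliary oxygen, and the trimethylsilyl triflate set free then promotes an intramolecular vinylogous Mukaiyama aldol addition of furan C5 (C11) to the tethered C12 aldehyde, so the whole is a formal [3+3] annulation whose closest precedents are the Mukaiyama aldol addition to acetals and the Lewis acid vinylogous aldol reaction of 2-silyloxyfurans. One ring is closed, the cyclohexane C1–C10–C11–C12–C13–C14, by a 6-(enolendo)-exo-trig attack of the furan on the aldehyde, and the temporary furanone ring is returned as the butenolide. C1 is set in the intermolecular event through an open antiperiplanar transition state in which the C13 chain of the oxocarbenium ion lies anti to the bulky furyl group, placing C15 and O14 syn along the C10–C1–C14–C13 chain. C11 and C12 are set in the ring closure through a chair-like transition state that keeps O14 equatorial, puts the flat thioester and not C15 in the axial site syn to the developing axial C20 methyl, and turns the Lewis acid-bound aldehyde oxygen outward and anti to the ring oxygen (the threo preference of Lewis acid-mediated silyloxyfuran aldol additions), which gives the 12α-hydroxyl trans to O11. The step needs chemoselectivity (acetal before aldehyde, ketene thioacetal before furan) and site selectivity in the furan (C5 and not C3), which the silyl triflate promoter, the higher nucleophilicity of the ketene thioacetal and the intrinsic C5 preference of 2-silyloxyfurans should secure.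

Step 7
Reactants: 13 annulated butenolide
Product: 14 cis-fused saturated γ-lactone (H10 α)
Conditions: H2 (1 atm), [Ir(cod)(PCy3)(py)]PF6 (5 mol%), CH2Cl2, rt
Reagents that add atoms: none
Why: Hydroxyl-directed homogeneous hydrogenation should deliver hydrogen to C10 from the face of the homoallylic 12α-hydroxyl, setting H10 α and the cis-fused lactone.

Step 8
Reactants: 14 saturated lactone
Product: 15 C12 α-mesylate
Conditions: MeSO2Cl, Et3N, CH2Cl2, 0 °C
Reagents that add atoms: methanesulfonyl chloride CS(=O)(=O)Cl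
Why: Sulfonylation of the only free hydroxyl through the sulfene; the C12 configuration is retained.

Step 9
Reactants: 15 mesylate
Product: 16 C2 aldehyde/C8 lactol
Conditions: i-Bu2AlH (2.3 equiv), CH2Cl2, −78 °C; aq. KNaC4H4O6
Reagents that add atoms: none
Why: i-Bu2AlH reduces the S-ethyl thioester to the aldehyde (stable tetrahedral intermediate at −78 °C) and the γ-lactone to the lactol in one operation; the lactol anomers are of no consequence.

Step 10
Reactants: 16 aldehyde lactol; 17 4-bromo-2-methylbut-1-ene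
Product: 19 C2 carbinol bearing the 3-methylbut-3-enyl chain (C2 epimers; lactol), via Grignard reagent 18 (not isolated)
Conditions: Mg, THF, rt (17 → 18); then 16, THF, −78 °C (2.5 equiv of 18); aq. NH4Cl
Reagents that add atoms: none
Why: Grignard addition to the free C2 aldehyde while the lactol stays masked as its magnesium alkoxide; the C2 configuration is irrelevant because C2 is oxidised in step 15.

Step 11
Reactants: 19 lactol carbinol; 20 allyl 4-methoxybenzyl ether
Product: 22 8-hydroxy-7-(4-methoxybenzyloxy)-6-ene seco compound (7R,8R; free tertiary O11–H), via alkoxyallylborane 21 (not isolated)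
Conditions: 20, sec-BuLi, THF, −78 °C; (−)-Ipc2BOMe; BF3·OEt2; then 19, −78 °C → rt; aq. NaHCO3, H2O2
Reagents that add atoms: none
Why: Brown γ-alkoxyallylboration of the lactol through its hydroxy aldehyde form proceeds by a Zimmerman–Traxler chair to the syn 8-hydroxy-7-alkoxy unit, and the (−)-Ipc2B reagent (from (+)-α-pinene) should set C7 as R by reagent control.

Step 12
Reactants: 22 seco mesylate
Product: 23 11β,12β-epoxide
Conditions: K2CO3, MeOH, 0 °C → rt
Reagents that add atoms: none
Why: Intramolecular Williamson displacement in which the tertiary O11 alkoxide attacks C12 anti to the mesylate (3-exo-tet), inverting C12 and giving the β-epoxide.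

Step 13
Reactants: 23 epoxy diene
Product: 24 ten-membered carbocycle (5Z olefin)
Conditions: second-generation Grubbs catalyst (10 mol%), toluene (1 mM), 80 °C
Reagents that add atoms: none
Why: Ring-closing metathesis between the C7 vinyl group and the 1,1-disubstituted C5 olefin; the ten-membered ring should accommodate only the Z trisubstituted alkene.

Step 14
Reactants: 24 macrocycle
Product: 25 auxiliary alcohol
Conditions: Bu4NF, THF, 0 °C → rt; aq. NH4Cl
Reagents that add atoms: none
Why: Fluoride cleavage of the silyl ether on the auxiliary.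

Step 15
Reactants: 25 triol
Product: 26 C2/C8/auxiliary triketone
Conditions: Dess–Martin periodinane (4.5 equiv), NaHCO3, CH2Cl2, rt
Reagents that add atoms: none
Why: Buffered Dess–Martin oxidation of the three secondary alcohols leaves the epoxide, the olefin and the benzylic ether untouched.

Step 16
Reactants: 26 triketone
Product: 27 C7 α-hydroxy ketone
Conditions: DDQ, CH2Cl2/pH 7 buffer, 0 °C
Reagents that add atoms: none
Why: Oxidative cleavage of the 4-methoxybenzyl ether by DDQ frees O7 without acid, which the epoxide would not tolerate.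

Step 17
Reactants: 27 hydroxy ketone; 28 2-(diethoxyphosphoryl)propanoic acid
Product: 29 C7 2-(diethoxyphosphoryl)propanoate
Conditions: DCC, DMAP (10 mol%), CH2Cl2, 0 °C → rt
Reagents that add atoms: none
Why: Steglich esterification of the only hydroxyl.

Step 18
Reactants: 29 phosphonate ester
Product: 31 butenolide (free C14 hydroxyl; C2 ketone), via auxiliary-bearing butenolide 30 (not isolated)
Conditions: LiCl, DBU, MeCN, 0 °C → rt
Reagents that add atoms: none
Why: Intramolecular Horner–Wadsworth–Emmons reaction under mild LiCl/amine conditions closes the butenolide onto the C8 ketone, and the same base should remove the auxiliary by E1cB elimination of its β-alkoxy ketone, freeing O14.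

Step 19
Reactants: 31 hydroxy ketone
Product: 32 C14 acetate
Conditions: Ac2O, DMAP, pyridine, rt
Reagents that add atoms: acetic anhydride CC(=O)OC(C)=O
Why: DMAP-catalysed acetylation of the only hydroxyl; the β-acetoxy ketone cannot eliminate because C1 is quaternary.

Step 20
Reactants: 32 keto acetate
Product: 33 (2S)-alcohol
Conditions: (R)-2-methyl-CBS-oxazaborolidine (0.3 equiv), catecholborane, toluene, −78 °C
Reagents that add atoms: none
Why: Corey–Bakshi–Shibata reduction with the quaternary C1 as the large and C3 as the small ketone substituent should give the 2S alcohol by reagent control, and catecholborane at −78 °C should spare the alkenes, lactone, acetate and epoxide.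

Step 21
Reactants: 33 (2S)-alcohol
Product: 34 CNP0220791.1
Conditions: (n-PrCO)2O, DMAP, Et3N, CH2Cl2, rt
Reagents that add atoms: butanoic anhydride CCCC(=O)OC(=O)CCC
Why: DMAP-catalysed acylation of the C2 hydroxyl completes the target.

**Compound list**

1 | S-ethyl propanethioate | CCC(=O)SCC | starting material
2 | trimethyl{[1-(ethylsulfanyl)prop-1-en-1-yl]oxy}silane (E/Z mixture) | CC=C(SCC)O[Si](C)(C)C | intermediate
3 | 5-methylfuran-2(5H)-one (racemic) | CC1OC(=O)C=C1 | starting material
4 | S-ethyl 2-{2-methyl-5-[(trimethylsilyl)oxy]-2,3-dihydrofuran-3-yl}propanethioate (diastereomer mixture, not isolated) | CCSC(=O)C(C)C1C=C(O[Si](C)(C)C)OC1C | intermediate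
5 | S-ethyl 2-(2-methyl-5-oxo-2,5-dihydrofuran-3-yl)propanethioate (diastereomer mixture) | CCSC(=O)C(C)C1=CC(=O)OC1C | intermediate
6 | {[1-(ethylsulfanyl)-2-{2-methyl-5-[(trimethylsilyl)oxy]furan-3-yl}prop-1-en-1-yl]oxy}trimethylsilane | CCSC(O[Si](C)(C)C)=C(C)c1cc(O[Si](C)(C)C)oc1C | intermediate
7 | methyl 3,3-dimethoxypropanoate | COC(=O)CC(OC)OC | starting material
8 | (2R,4R)-pentane-2,4-diol | C[C@@H](O)C[C@@H](C)O | starting material
9 | methyl 2-[(4R,6R)-4,6-dimethyl-1,3-dioxan-2-yl]acetate | COC(=O)CC1O[C@H](C)C[C@@H](C)O1 | intermediate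
10 | 2-[(4R,6R)-4,6-dimethyl-1,3-dioxan-2-yl]acetaldehyde | O=CCC1O[C@H](C)C[C@@H](C)O1 | intermediate
11 | S-ethyl (2S,3R)-3-{[(2R,4R)-4-[(tert-butyldimethylsilyl)oxy]pentan-2-yl]oxy}-2-methyl-2-{2-methyl-5-[(trimethylsilyl)oxy]furan-3-yl}-5-oxopentanethioate (not isolated) | CCSC(=O)[C@@](C)(c1cc(O[Si](C)(C)C)oc1C)[C@@H](CC=O)O[C@H](C)C[C@@H](C)O[Si](C)(C)C(C)(C)C | intermediate
12 | C12 O-trimethylsilyl ether of 13 (not isolated) | CCSC(=O)[C@@]1(C)C2=CC(=O)O[C@]2(C)[C@@H](O[Si](C)(C)C)C[C@H]1O[C@H](C)C[C@@H](C)O[Si](C)(C)C(C)(C)C | intermediate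
13 | S-ethyl (4S,5R,7S,7aS)-5-{[(2R,4R)-4-[(tert-butyldimethylsilyl)oxy]pentan-2-yl]oxy}-7-hydroxy-4,7a-dimethyl-2-oxo-2,4,5,6,7,7a-hexahydro-1-benzofuran-4-carbothioate | CCSC(=O)[C@@]1(C)C2=CC(=O)O[C@]2(C)[C@@H](O)C[C@H]1O[C@H](C)C[C@@H](C)O[Si](C)(C)C(C)(C)C | intermediate
14 | (3aS,4S,5R,7S,7aS)-octahydro analogue of 13 (C9–C10 saturated, H10 α, cis-fused lactone) | CCSC(=O)[C@@]1(C)[C@@H]2CC(=O)O[C@]2(C)[C@@H](O)C[C@H]1O[C@H](C)C[C@@H](C)O[Si](C)(C)C(C)(C)C | intermediate
15 | C12 α-methanesulfonate of 14 | CCSC(=O)[C@@]1(C)[C@@H]2CC(=O)O[C@]2(C)[C@@H](OS(C)(=O)=O)C[C@H]1O[C@H](C)C[C@@H](C)O[Si](C)(C)C(C)(C)C | intermediate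
16 | 15 with the thioester reduced to the C2 aldehyde and the lactone to the C8 lactol (anomer mixture) | O=C[C@@]1(C)[C@@H]2CC(O)O[C@]2(C)[C@@H](OS(C)(=O)=O)C[C@H]1O[C@H](C)C[C@@H](C)O[Si](C)(C)C(C)(C)C | intermediate
17 | 4-bromo-2-methylbut-1-ene | C=C(C)CCBr | starting material
18 | bromo(3-methylbut-3-en-1-yl)magnesium (not isolated) | C=C(C)CC[Mg]Br | intermediate
19 | 16 after addition of the 3-methylbut-3-enyl group to C2 (secondary C2 alcohol, epimer mixture; lactol; C12 α-mesylate) | C=C(C)CCC(O)[C@@]1(C)[C@@H]2CC(O)O[C@]2(C)[C@@H](OS(C)(=O)=O)C[C@H]1O[C@H](C)C[C@@H](C)O[Si](C)(C)C(C)(C)C | intermediate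
20 | 1-methoxy-4-[(prop-2-en-1-yloxy)methyl]benzene (allyl 4-methoxybenzyl ether) | C=CCOCc1ccc(OC)cc1 | starting material
21 | (Z)-[3-(4-methoxybenzyloxy)prop-2-en-1-yl]bis[(1R,2S,3R,5R)-isopinocampheyl]borane (not isolated) | COc1ccc(CO/C=C\CB([C@@H]2C[C@@H]3C[C@H]([C@H]2C)C3(C)C)[C@@H]2C[C@@H]3C[C@H]([C@H]2C)C3(C)C)cc1 | intermediate
22 | seco compound: C10 (H α) carries C9H2–C8H(OH)–C7H(OPMB)–CH=CH2 (7R,8R); free tertiary O11–H (β); C12 α-mesylate; C14 α-O-aux; C2 carbinol chain (epimers) | C=C(C)CCC(O)[C@@]1(C)[C@H](C[C@@H](O)[C@H](OCc2ccc(OC)cc2)C=C)[C@](C)(O)[C@@H](OS(C)(=O)=O)C[C@H]1O[C@H](C)C[C@@H](C)O[Si](C)(C)C(C)(C)C | intermediate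
23 | 22 after ring closure to the 11β,12β-epoxide (C12 inverted) | C=C(C)CCC(O)[C@@]1(C)[C@H](C[C@@H](O)[C@H](OCc2ccc(OC)cc2)C=C)[C@]2(C)O[C@@H]2C[C@H]1O[C@H](C)C[C@@H](C)O[Si](C)(C)C(C)(C)C | intermediate
24 | ten-membered carbocycle C1–C10 closed at the 5Z C5=C6 bond; C2–OH (epimers), 7R-OPMB, 8R-OH, 11β,12β-epoxide, 14α-O-aux | OC1CC/C(C)=C\[C@@H](OCc2ccc(OC)cc2)[C@H](O)C[C@@H]3[C@]4(C)O[C@@H]4C[C@@H](O[C@H](C)C[C@@H](C)O[Si](C)(C)C(C)(C)C)[C@@]13C | intermediate
25 | 24 without the silyl group (auxiliary = (2R,4R)-4-hydroxypentan-2-yl) | OC1CC/C(C)=C\[C@@H](OCc2ccc(OC)cc2)[C@H](O)C[C@@H]3[C@]4(C)O[C@@H]4C[C@@H](O[C@H](C)C[C@@H](C)O)[C@@]13C | intermediate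
26 | triketone: C2 ketone, C8 ketone, auxiliary as (R)-4-oxopentan-2-yl ether; 7R-OPMB | O=C1CC/C(C)=C\[C@@H](OCc2ccc(OC)cc2)C(=O)C[C@@H]3[C@]4(C)O[C@@H]4C[C@@H](O[C@H](C)CC(C)=O)[C@@]13C | intermediate
27 | 26 with free 7R hydroxyl | O=C1CC/C(C)=C\[C@@H](O)C(=O)C[C@@H]3[C@]4(C)O[C@@H]4C[C@@H](O[C@H](C)CC(C)=O)[C@@]13C | intermediate
28 | 2-(diethoxyphosphoryl)propanoic acid (racemic) | CCOP(=O)(OCC)C(C)C(=O)O | starting material
29 | O7 2-(diethoxyphosphoryl)propanoate of 27 (epimers at the phosphonate carbon) | O=C1CC/C(C)=C\[C@@H](OC(=O)C(C)P(=O)(OCC)OCC)C(=O)C[C@@H]3[C@]4(C)O[C@@H]4C[C@@H](O[C@H](C)CC(C)=O)[C@@]13C | intermediate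
30 | butenolide O7–C19(=O)–C17(C18)=C8 closed; auxiliary ketone ether on O14; C2 ketone (not isolated) | O=C1CC/C(C)=C\[C@H]2OC(=O)C(C)=C2C[C@@H]3[C@]4(C)O[C@@H]4C[C@@H](O[C@H](C)CC(C)=O)[C@@]13C | intermediate
31 | 30 without the auxiliary: free 14α-hydroxyl, C2 ketone | O=C1CC/C(C)=C\[C@H]2OC(=O)C(C)=C2C[C@@H]3[C@]4(C)O[C@@H]4C[C@@H](O)[C@@]13C | intermediate
32 | 14-O-acetate of 31 | O=C1CC/C(C)=C\[C@H]2OC(=O)C(C)=C2C[C@@H]3[C@]4(C)O[C@@H]4C[C@@H](OC(C)=O)[C@@]13C | intermediate
33 | (2S)-alcohol from 32 | O[C@H]1CC/C(C)=C\[C@H]2OC(=O)C(C)=C2C[C@@H]3[C@]4(C)O[C@@H]4C[C@@H](OC(C)=O)[C@@]13C | intermediate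
34 | CNP0220791.1 (1R,2S,5Z,7R,10S,11S,12R,14R) | CCCC(=O)O[C@H]1CC/C(C)=C\[C@H]2OC(=O)C(C)=C2C[C@@H]2[C@]3(C)O[C@@H]3C[C@@H](OC(C)=O)[C@@]12C | target

**Step count and risks**

Total step count: 21. Longest linear sequence: 19 steps (steps 1–3 and 6–21; steps 4–5 are a side branch).

Steps most likely to fail:

1. Step 6. What may go wrong: wrong pairing of the two nucleophilic sites with the two electrophilic termini in one flask, oligomerisation by intermolecular attack of the furan on a second oxocarbenium ion, or loss of facial control in either bond formation. Fallback (known reactions run separately; sets out from 5 and 10, returns at 13): 5 is silylated with t-BuMe2SiOTf/Et3N to the isolable bis(tert-butyldimethylsilyl) dinucleophile F1. A silyl triflate-catalysed Mukaiyama aldol addition of F1 to the acetal of 10 at −78 °C, quenched cold, should give the isolated aldehyde-tethered tert-butyldimethylsilyloxyfuran F2. A separate BF3·OEt2-mediated intramolecular vinylogous Mukaiyama aldol reaction at high dilution then closes the cyclohexane to 13.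

2. Step 13. What may go wrong: intermolecular metathesis (oligomerisation) outrunning closure of the strained ten-membered ring, or slow engagement of the 1,1-disubstituted olefin. Fallback (temporary tether; sets out from 23, returns at 25): O2 and O8 of 23 are bridged with 1,3-dichloro-1,1,3,3-tetraisopropyldisiloxane (imidazole, DMF) to the disiloxane-bridged diene F3, which holds the two olefin-bearing arms together. Ring-closing metathesis with the second-generation Hoveyda–Grubbs catalyst should give the bridged macrocycle F4. Bu4NF then removes the disiloxane and the silyl ether of the auxiliary together to give 25.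

3. Step 18. What may go wrong: base-induced epimerisation at C7 (α to the ketone and allylic) before olefination, or retro-aldol opening across C1–C14 once O14 is free in the basic medium. Fallback (neutral Wittig route, auxiliary removed separately; sets out from 27, returns at 31): 27 is acylated with 2-bromopropanoyl bromide/pyridine to the 2-bromopropanoate F5. PPh3 in MeCN gives the phosphonium bromide F6. Et3N generates the stabilised ylide, which closes the butenolide by intramolecular Wittig reaction to 30, isolated here. Piperidinium acetate in benzene then cleaves the auxiliary by β-elimination to 31.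

Further compounds
F1 | step 6 | tert-butyl{[1-(ethylsulfanyl)-2-{5-[(tert-butyldimethylsilyl)oxy]-2-methylfuran-3-yl}prop-1-en-1-yl]oxy}dimethylsilane | CCSC(O[Si](C)(C)C(C)(C)C)=C(C)c1cc(O[Si](C)(C)C(C)(C)C)oc1C
F2 | step 6 | S-ethyl (2S,3R)-3-{[(2R,4R)-4-[(tert-butyldimethylsilyl)oxy]pentan-2-yl]oxy}-2-{5-[(tert-butyldimethylsilyl)oxy]-2-methylfuran-3-yl}-2-methyl-5-oxopentanethioate | CCSC(=O)[C@@](C)(c1cc(O[Si](C)(C)C(C)(C)C)oc1C)[C@@H](CC=O)O[C@H](C)C[C@@H](C)O[Si](C)(C)C(C)(C)C
F3 | step 13 | O2,O8-(1,1,3,3-tetraisopropyldisiloxane-1,3-diyl) derivative of 23 | C=C(C)CCC1O[Si](C(C)C)(C(C)C)O[Si](C(C)C)(C(C)C)O[C@@H]([C@H](OCc2ccc(OC)cc2)C=C)C[C@@H]2[C@]3(C)O[C@@H]3C[C@@H](O[C@H](C)C[C@@H](C)O[Si](C)(C)C(C)(C)C)[C@@]12C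
F4 | step 13 | O2,O8-(1,1,3,3-tetraisopropyldisiloxane-1,3-diyl) derivative of 24 | C15CC/C(C)=C\[C@@H](OCc2ccc(OC)cc2)[C@H](O[Si](C(C)C)(C(C)C)O[Si](C(C)C)(C(C)C)O5)C[C@@H]3[C@]4(C)O[C@@H]4C[C@@H](O[C@H](C)C[C@@H](C)O[Si](C)(C)C(C)(C)C)[C@@]13C
F5 | step 18 | O7 2-bromopropanoate of 27 | O=C1CC/C(C)=C\[C@@H](OC(=O)C(C)Br)C(=O)C[C@@H]3[C@]4(C)O[C@@H]4C[C@@H](O[C@H](C)CC(C)=O)[C@@]13C
F6 | step 18 | triphenylphosphonium bromide from F5 | O=C1CC/C(C)=C\[C@@H](OC(=O)C(C)[P+](c2ccccc2)(c2ccccc2)c2ccccc2)C(=O)C[C@@H]3[C@]4(C)O[C@@H]4C[C@@H](O[C@H](C)CC(C)=O)[C@@]13C.[Br-]
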